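This flask holds half the solid substrate of the winter run, so at the winter rate its solid should be gone before the reading.

| setting | winter | flask |
|---|---|---|
| solid substrate | 0.10 M | 0.050 M |
| remark | run made earlier |  |
| time |  | 4.0 h |

winter run (percent of the solid substrate charged)

| time / min | ring / % | starting material / % | solid substrate / % |
|---|---|---|---|
| 6.00 | 0 | 3.1 | 96.8 |
| 15.0 | 1.3 | 6.3 | 94.4 |
| 30.0 | 0 | 9.5 | 89.2 |
| 50.0 | 0.8 | 14.3 | 83.7 |

(readings scatter by 1 percentage point)

- solid, in amounts per volume of the solution: solid substrate
- at the start none of the solid substrate is in solution
- starting material is what solid substrate becomes in solution
- starting material means what is dissolved; the solid is not counted in it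

* the ring standing at 4.0 h, as a percentage of the solid substrate charged
* concentration of starting material in solution at 4.0 h, in percent of saturation

To whoever takes the bench: the flask holds solid substrate dissolving into starting material, with ring forming slowly from that. By 50.0 min the winter solid had lost 0.0196 M h⁻¹, as a reading. I take this rate as zero order in the solid, so my emptying time, the charge divided by that rate, is 2.56 h. That is earlier than the 4.0 h reading, provided the solution does not saturate first. The winter readings show no saturation level, so I give no figure for it. Leave stirring, volume and temperature alone, since the emptying time assumes the winter ones.

For ring, the last winter readings give 0.134 h⁻¹, loosely, with a scatter of 1 percentage point. With dissolved material rising steadily until the emptying time and then standing whole, ring reaches 36.5 %, which I hold as a ceiling.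

The forecast differs from my reckoning: ring 5 % (0.5 % to 14 %) and saturation 65 % (25 % to 100 %), on the ground “If dissolution scales with the solid present”. The flask gives ring 20.6 %, under my ceiling, saturation 53.4 %, and solid substrate 0 %.

    2 starting material → open dimer (k = 4.16 M⁻¹ h⁻¹)
    solid substrate ⇌ starting material, rate k2*(cs2 - [starting material]) while solid is left; crystals form when [starting material] > cs2 (solubility = 44.0 mM, k = 0.593 h⁻¹)
    starting material → ring (k = 0.123 h⁻¹)

The neighbour flask, charged with 0.12 M and read at the same time, has an emptying time of 6.13 h, later than 4.0 h, so solid should still stand there. The steady rate leaves 34.7 % of its charge as solid, and that flask shows solid substrate at 54.8 %, with open dimer at 13.8 % and ring at 8.66 %.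

The data come from a simulation with made-up constants, and the scatter is random.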